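**Plan**

Locants: oxane O1, C2 (3,4-dihydroxy-5-methoxyphenyl), C3, C4 (OH), C5, C6, then C7–C8 out to the catechol ring. C6 stands 1,5 to the benzylic C2 oxygen and carries a two-carbon arm, so a terminal C6=C7 alkene can take up O1 at C6 and carbon monoxide at C7 in one palladium(II) step.
Retrosynthetic cuts, in order: the four O–benzyl bonds; C8–aryl (catechol ring); O1–C6 together with C7–C8 (alkenediol, CO, methanol); the C2 carbinol back to a ketone; C2–C3 (aryl dithiane anion plus epoxide); C5–C6 (vinyl Grignard plus epichlorohydrin).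
Forward: the C2–C7 chain is joined at C2–C3, the oxane (the only ring made) closes in step 8 with C8 arriving as an ester carbon, the catechol ring is coupled to C8 after reduction and bromination, and hydrogenolysis ends the route.
Stereochemistry: C4 comes from (S)-epichlorohydrin, C2 from a hydroxyl-directed 1,3-syn ketone reduction, and C6 from the chair-like oxypalladation (2,6-cis).

Key step: step 8

Remark: Ar denotes 3,4-bis(benzyloxy)-5-methoxyphenyl. Compounds 1, 4, 5 and 18 are assumed to be purchased. Locants C2–C8 in the Why lines are those of the target.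

Step 1
Reactants: 1 3,4-dihydroxy-5-methoxybenzaldehyde
Product: 2 3,4-bis(benzyloxy)-5-methoxybenzaldehyde
Conditions: BnBr (2.4 equiv), K2CO3, DMF, 60 °C
Reagents that add atoms: benzyl bromide, BrCc1ccccc1
Why: Williamson etherification, in which both phenoxides are benzylated by SN2 while the aldehyde stays untouched; no stereocentre is involved.

Step 2
Reactants: 2 3,4-bis(benzyloxy)-5-methoxybenzaldehyde
Product: 3 2-Ar-1,3-dithiane
Conditions: HS(CH2)3SH (1.1 equiv), I2 (10 mol %), CH2Cl2, rt
Reagents that add atoms: propane-1,3-dithiol, SCCCS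
Why: Iodine-catalysed dithioacetalisation of an aromatic aldehyde is mild enough to leave the aryl benzyl and methyl ethers intact and installs the acyl-anion equivalent for C2.

Step 3
Reactants: 4 (S)-epichlorohydrin; 5 vinylmagnesium bromide
Product: 6 (2S)-1-chloropent-4-en-2-ol
Conditions: CuI (10 mol %), THF, −78 → −30 °C
Reagents that add atoms: none
Why: Copper-catalysed Grignard opening of the epoxide at its unsubstituted carbon (SN2) forms C5–C6 without touching the carbinol carbon, so the S configuration (the later C4) is carried over from 4.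

Step 4
Reactants: 6 (2S)-1-chloropent-4-en-2-ol
Product: 7 (2S)-2-(prop-2-en-1-yl)oxirane
Conditions: powdered NaOH, Et2O, 0 °C → rt, then distillation
Reagents that add atoms: none
Why: Intramolecular Williamson reaction (3-exo-tet) of the chlorohydrin closes the epoxide at the primary carbon, so the C–O bond at the stereocentre is not broken and its configuration is retained.

Step 5
Reactants: 3 2-Ar-1,3-dithiane; 7 (2S)-2-(prop-2-en-1-yl)oxirane
Product: 9 (2S)-1-(2-Ar-1,3-dithian-2-yl)pent-4-en-2-ol, via 2-lithio-2-Ar-1,3-dithiane 8 (not isolated)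
Conditions: n-BuLi, THF, −30 °C; then 7, −78 → 0 °C
Reagents that add atoms: none
Why: Corey–Seebach umpolung, in which the 2-aryl dithiane is deprotonated at C2 and the carbanion opens the monosubstituted epoxide at its CH2 terminus, forming C2–C3 and leaving the carbinol centre (C4, S) untouched.

Step 6
Reactants: 9 (2S)-1-(2-Ar-1,3-dithian-2-yl)pent-4-en-2-ol
Product: 10 (3S)-1-Ar-3-hydroxyhex-5-en-1-one
Conditions: MeI (excess), CaCO3, MeCN/H2O 9:1, 45 °C
Reagents that add atoms: water, O
Why: S-Methylation turns the dithioacetal into a leaving group and water hydrolyses it to the aryl ketone under CaCO3-buffered, near-neutral conditions that should spare the alkene, the benzyl ethers and the β-hydroxy ketone.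

Step 7
Reactants: 10 (3S)-1-Ar-3-hydroxyhex-5-en-1-one
Product: 12 (1S,3S)-1-Ar-hex-5-ene-1,3-diol, via diethylboron chelate of the hydroxy ketone 11 (not isolated)
Conditions: Et2BOMe (1.1 equiv), THF/MeOH 4:1, −78 °C; then NaBH4, −78 °C
Reagents that add atoms: none
Why: Narasaka–Prasad reduction, in which the boron chelate holds the β-alkoxy ketone in a half-chair and external hydride adds axially to give the 1,3-syn diol, so the new benzylic centre (C2) should be S under control of the C4 centre.

Step 8
Reactants: 12 (1S,3S)-1-Ar-hex-5-ene-1,3-diol; 13 carbon monoxide; 14 methanol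
Product: 15 methyl 2-[(2R,4S,6S)-6-Ar-4-hydroxyoxan-2-yl]acetate
Conditions: PdCl2 (10 mol %), CuCl2 (3 equiv), NaOAc (3 equiv), CO (1 atm), MeOH, rt
Reagents that add atoms: none
Why: Palladium(II) coordinates the terminal alkene and the benzylic C2 hydroxyl adds anti to it, forming O1–C6; CO then inserts into the primary C7–Pd bond (forming C7–C8) and methanol cleaves the acyl palladium to the methyl ester, with CuCl2 returning Pd(0) to Pd(II). The closest known reaction is the Semmelhack intramolecular alkoxycarbonylation of hydroxy alkenes, which is established for 5-ene-1,3-diols. The oxane is the only ring formed and closes in the 6-exo-trig mode. The new stereocentre C6 is set by the existing C2 centre through a chair-like transition state with the aryl group and the palladium-bound alkene arm both equatorial, which should give the 2,6-cis oxane. The step needs the benzylic hydroxyl to react in preference to the C4 hydroxyl and the ester to stay open: the C4 hydroxyl could only close an oxetane (4-exo) or add 5-endo, and being axial and trans to the new arm it cannot lactonise. NaOAc takes up the HCl released so that the electron-rich benzylic C–O bonds are not ionised.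

Step 9
Reactants: 15 methyl 2-[(2R,4S,6S)-6-Ar-4-hydroxyoxan-2-yl]acetate
Product: 16 (2S,4S,6S)-2-Ar-6-(2-hydroxyethyl)oxan-4-ol
Conditions: LiAlH4, THF, 0 °C
Reagents that add atoms: none
Why: Hydride reduction of the ester to the primary alcohol (C8 becomes CH2OH); the benzyl ethers, the oxane and all three stereocentres are inert to LiAlH4.

Step 10
Reactants: 16 (2S,4S,6S)-2-Ar-6-(2-hydroxyethyl)oxan-4-ol
Product: 17 (2S,4S,6R)-2-Ar-6-(2-bromoethyl)oxan-4-ol
Conditions: CBr4 (1.2 equiv), PPh3 (1.3 equiv), CH2Cl2, 0 °C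
Reagents that add atoms: carbon tetrabromide, BrC(Br)(Br)Br
Why: Appel reaction, in which the unhindered primary alcohol forms the alkoxyphosphonium ion and is displaced by bromide (SN2) much faster than the axial secondary C4 hydroxyl when the reagents are kept near one equivalent; the descriptor at C6 changes only because of ligand priorities.

Step 11
Reactants: 18 4-bromobenzene-1,2-diol (4-bromocatechol)
Product: 19 1,2-bis(benzyloxy)-4-bromobenzene
Conditions: BnBr (2.4 equiv), K2CO3, DMF, 60 °C
Reagents that add atoms: benzyl bromide, BrCc1ccccc1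
Why: Williamson etherification of both catechol hydroxyls, giving the same benzyl protection as on the other ring so that one final operation removes all four groups.

Step 12
Reactants: 17 (2S,4S,6R)-2-Ar-6-(2-bromoethyl)oxan-4-ol; 19 1,2-bis(benzyloxy)-4-bromobenzene
Product: 20 (2S,4S,6S)-2-Ar-6-{2-[3,4-bis(benzyloxy)phenyl]ethyl}oxan-4-ol
Conditions: NiI2·xH2O (10 mol %), 4,4′-di-tert-butyl-2,2′-bipyridine (10 mol %), NaI (25 mol %), pyridine (10 mol %), Zn dust (2 equiv), DMPU, 60 °C
Reagents that add atoms: none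
Why: Nickel-catalysed reductive cross-electrophile coupling, in which the aryl bromide adds oxidatively to bipyridine-ligated nickel(0), the primary alkyl bromide (through the iodide) enters as a radical and reductive elimination forms the C8–aryl bond with zinc as terminal reductant; free hydroxyl groups and aryl benzyl ethers are tolerated by this reaction type and no stereocentre is touched.

Step 13
Reactants: 20 (2S,4S,6S)-2-Ar-6-{2-[3,4-bis(benzyloxy)phenyl]ethyl}oxan-4-ol
Product: 21 (2S,4S,6S)-2-(3,4-dihydroxy-5-methoxyphenyl)-6-[2-(3,4-dihydroxyphenyl)ethyl]oxan-4-ol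
Conditions: H2 (1 atm), 10 % Pd/C, EtOAc/MeOH, rt
Reagents that add atoms: none
Why: Catalytic hydrogenolysis cleaves the four aryl benzyl ethers, while the cyclic C2–O1 bond, a hindered secondary dialkyl benzylic ether, should react far more slowly under neutral conditions if the reaction is stopped after uptake of four equivalents of hydrogen.

**Compound list**

1 | 3,4-dihydroxy-5-methoxybenzaldehyde | COc1cc(C=O)cc(O)c1O | starting material
2 | 3,4-bis(benzyloxy)-5-methoxybenzaldehyde | COc1cc(C=O)cc(OCc2ccccc2)c1OCc1ccccc1 | intermediate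
3 | 2-[3,4-bis(benzyloxy)-5-methoxyphenyl]-1,3-dithiane | COc1cc(C2SCCCS2)cc(OCc2ccccc2)c1OCc1ccccc1 | intermediate
4 | (S)-epichlorohydrin, (2S)-2-(chloromethyl)oxirane | ClC[C@@H]1CO1 | starting material
5 | vinylmagnesium bromide | C=C[Mg]Br | starting material
6 | (2S)-1-chloropent-4-en-2-ol | ClC[C@@H](O)CC=C | intermediate
7 | (2S)-2-(prop-2-en-1-yl)oxirane | C=CC[C@H]1CO1 | intermediate
8 | 2-lithio-2-[3,4-bis(benzyloxy)-5-methoxyphenyl]-1,3-dithiane | COc1cc(C2([Li])SCCCS2)cc(OCc2ccccc2)c1OCc1ccccc1 | intermediate (not isolated)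
9 | (2S)-1-{2-[3,4-bis(benzyloxy)-5-methoxyphenyl]-1,3-dithian-2-yl}pent-4-en-2-ol | COc1cc(C2(C[C@@H](O)CC=C)SCCCS2)cc(OCc2ccccc2)c1OCc1ccccc1 | intermediate
10 | (3S)-1-[3,4-bis(benzyloxy)-5-methoxyphenyl]-3-hydroxyhex-5-en-1-one | COc1cc(C(=O)C[C@@H](O)CC=C)cc(OCc2ccccc2)c1OCc1ccccc1 | intermediate
11 | (3S)-1-[3,4-bis(benzyloxy)-5-methoxyphenyl]-3-[(diethylboranyl)oxy]hex-5-en-1-one (boron chelate) | COc1cc(C(=O)C[C@H](CC=C)OB(CC)CC)cc(OCc2ccccc2)c1OCc1ccccc1 | intermediate (not isolated)
12 | (1S,3S)-1-[3,4-bis(benzyloxy)-5-methoxyphenyl]hex-5-ene-1,3-diol | COc1cc([C@@H](O)C[C@@H](O)CC=C)cc(OCc2ccccc2)c1OCc1ccccc1 | intermediate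
13 | carbon monoxide | [C-]#[O+] | starting material
14 | methanol | CO | starting material
15 | methyl 2-[(2R,4S,6S)-6-[3,4-bis(benzyloxy)-5-methoxyphenyl]-4-hydroxyoxan-2-yl]acetate | COc1cc([C@@H]2C[C@@H](O)C[C@H](CC(=O)OC)O2)cc(OCc2ccccc2)c1OCc1ccccc1 | intermediate
16 | (2S,4S,6S)-2-[3,4-bis(benzyloxy)-5-methoxyphenyl]-6-(2-hydroxyethyl)oxan-4-ol | COc1cc([C@@H]2C[C@@H](O)C[C@H](CCO)O2)cc(OCc2ccccc2)c1OCc1ccccc1 | intermediate
17 | (2S,4S,6R)-2-[3,4-bis(benzyloxy)-5-methoxyphenyl]-6-(2-bromoethyl)oxan-4-ol | COc1cc([C@@H]2C[C@@H](O)C[C@H](CCBr)O2)cc(OCc2ccccc2)c1OCc1ccccc1 | intermediate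
18 | 4-bromobenzene-1,2-diol (4-bromocatechol) | Oc1ccc(Br)cc1O | starting material
19 | 1,2-bis(benzyloxy)-4-bromobenzene | Brc1ccc(OCc2ccccc2)c(OCc2ccccc2)c1 | intermediate
20 | (2S,4S,6S)-2-[3,4-bis(benzyloxy)-5-methoxyphenyl]-6-{2-[3,4-bis(benzyloxy)phenyl]ethyl}oxan-4-ol | COc1cc([C@@H]2C[C@@H](O)C[C@H](CCc3ccc(OCc4ccccc4)c(OCc4ccccc4)c3)O2)cc(OCc2ccccc2)c1OCc1ccccc1 | intermediate
21 | (2S,4S,6S)-2-(3,4-dihydroxy-5-methoxyphenyl)-6-[2-(3,4-dihydroxyphenyl)ethyl]oxan-4-ol | COc1cc([C@@H]2C[C@@H](O)C[C@H](CCc3ccc(O)c(O)c3)O2)cc(O)c1O | target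

**Count and risks**

Total step count: 13.
Longest linear sequence: 10 steps (steps 1, 2, 5, 6, 7, 8, 9, 10, 12, 13 from 1; equally steps 3, 4, 5–10, 12, 13 from 4).

Steps most likely to fail:

Step 8. The acid released on reoxidation may ionise the electron-rich benzylic C–O bond, leading to methanolysis or loss of configuration at C2. Carbonylation starting at the homoallylic C4 hydroxyl may also consume the alkene before the 6-exo oxypalladation. Fallback: from 12, cross-metathesis with methyl acrylate (Hoveyda–Grubbs II catalyst, CH2Cl2, 40 °C) should give methyl (2E,5S,7S)-7-[3,4-bis(benzyloxy)-5-methoxyphenyl]-5,7-dihydroxyhept-2-enoate F1. Catalytic KOtBu in THF (−20 → 0 °C) should then close the oxane by a reversible intramolecular oxa-Michael addition of the benzylic alkoxide, the diequatorial 2,6-cis isomer being favoured at equilibrium. The sequence rejoins the route at 15.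

Step 12. The alkyl bromide may be reduced or homocoupled faster than the electron-rich aryl bromide enters the nickel cycle, and the free hydroxyl may slow the catalyst. Fallback: from 15, MeNH(OMe)·HCl and iPrMgCl (THF, −20 °C) should give 2-[(2R,4S,6S)-6-[3,4-bis(benzyloxy)-5-methoxyphenyl]-4-hydroxyoxan-2-yl]-N-methoxy-N-methylacetamide F2. The Grignard reagent [3,4-bis(benzyloxy)phenyl]magnesium bromide F3 (from 19 and Mg, THF) should add to it to give 2-[(2R,4S,6S)-6-[3,4-bis(benzyloxy)-5-methoxyphenyl]-4-hydroxyoxan-2-yl]-1-[3,4-bis(benzyloxy)phenyl]ethan-1-one F4. NaBH4 (MeOH, 0 °C) should reduce this to (2R,4S,6S)-2-{2-[3,4-bis(benzyloxy)phenyl]-2-hydroxyethyl}-6-[3,4-bis(benzyloxy)-5-methoxyphenyl]oxan-4-ol F5 as a mixture of C8 epimers. Hydrogenolysis (H2, Pd/C, EtOAc/MeOH, trace HCl) should then remove the para-oxygen-activated C8 hydroxyl together with the four benzyl groups, rejoining the route at 21.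

Step 13. Over-reduction may occur, that is, hydrogenolysis of the cyclic benzylic C2–O1 bond once the para oxygen is unmasked, and the freed catechols may oxidise in air during isolation. Fallback: from 20, non-reductive debenzylation with BCl3 and pentamethylbenzene as cation scavenger (CH2Cl2, −78 °C) should leave the aryl methyl ether in place and lead directly to 21. No new compound is made (F0).

**Further compounds**

F1 | step 8 | methyl (2E,5S,7S)-7-[3,4-bis(benzyloxy)-5-methoxyphenyl]-5,7-dihydroxyhept-2-enoate | COc1cc([C@@H](O)C[C@@H](O)C/C=C/C(=O)OC)cc(OCc2ccccc2)c1OCc1ccccc1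
F2 | step 12 | 2-[(2R,4S,6S)-6-[3,4-bis(benzyloxy)-5-methoxyphenyl]-4-hydroxyoxan-2-yl]-N-methoxy-N-methylacetamide | COc1cc([C@@H]2C[C@@H](O)C[C@H](CC(=O)N(C)OC)O2)cc(OCc2ccccc2)c1OCc1ccccc1
F3 | step 12 | [3,4-bis(benzyloxy)phenyl]magnesium bromide | Br[Mg]c1ccc(OCc2ccccc2)c(OCc2ccccc2)c1
F4 | step 12 | 2-[(2R,4S,6S)-6-[3,4-bis(benzyloxy)-5-methoxyphenyl]-4-hydroxyoxan-2-yl]-1-[3,4-bis(benzyloxy)phenyl]ethan-1-one | COc1cc([C@@H]2C[C@@H](O)C[C@H](CC(=O)c3ccc(OCc4ccccc4)c(OCc4ccccc4)c3)O2)cc(OCc2ccccc2)c1OCc1ccccc1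
F5 | step 12 | (2R,4S,6S)-2-{2-[3,4-bis(benzyloxy)phenyl]-2-hydroxyethyl}-6-[3,4-bis(benzyloxy)-5-methoxyphenyl]oxan-4-ol (both C8 epimers) | COc1cc([C@@H]2C[C@@H](O)C[C@H](CC(O)c3ccc(OCc4ccccc4)c(OCc4ccccc4)c3)O2)cc(OCc2ccccc2)c1OCc1ccccc1
F0 | step 13 | none | none
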